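**Retrosynthetic overview**
1. The C8 aldehyde goes on last, by Duff formylation of 7-hydroxychromone 11 at its only free aromatic position.
2. The pyranone ring and the C3–CH2Ar bond are made together in the new step: reductive benzylation–annulation of o-hydroxyaryl enaminone 6 with 4-methoxybenzaldehyde and Hantzsch ester.
3. Enaminone 6 comes from o-hydroxyacetophenone 5 and DMF-DMA. The phenol oxygen of 5 (future O1) is installed by ketone-directed Pd-catalysed ortho-C–H hydroxylation, which fixes the 5-OMe/6-Me/7-O pattern without isomers.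
4. Ketone 3 comes from commercial 2',4'-dihydroxy-3'-methylacetophenone by 4-O-pivaloylation and 2-O-methylation.
5. Ring order: both benzene rings are bought; the pyranone ring is the only ring formed (step 5).

Assumption: the target has no stereocentre and is achiral, so "single enantiomer" needs no stereocontrol; the only stereo-element on the way is the E double bond of enaminone 6.

**Step 1**
Reactants: 1 2',4'-dihydroxy-3'-methylacetophenone
Product: 2 4-acetyl-3-hydroxy-2-methylphenyl pivalate
Conditions: PivCl (1.05 equiv), Et3N (1.2 equiv), CH2Cl2, 0 °C to rt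
Reagents that add atoms: pivaloyl chloride, CC(C)(C)C(=O)Cl
Why: Selective O-acylation; the 2-OH is hydrogen-bonded to the acetyl group and flanked by the methyl, so only the free 4-OH reacts.

**Step 2**
Reactants: 2 4-acetyl-3-hydroxy-2-methylphenyl pivalate
Product: 3 4-acetyl-3-methoxy-2-methylphenyl pivalate
Conditions: MeI (3 equiv), K2CO3 (2 equiv), DMF, 40 °C
Reagents that add atoms: iodomethane, CI
Why: Williamson O-methylation of the remaining chelated phenol; the hindered pivalate, shielded by the ortho methyl, stays in place under anhydrous carbonate.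

**Step 3**
Reactants: 3 4-acetyl-3-methoxy-2-methylphenyl pivalate
Product: 5 4-acetyl-5-hydroxy-3-methoxy-2-methylphenyl pivalate, via aryl trifluoroacetate 4 (not isolated)
Conditions: Pd(TFA)2 (10 mol %), PhI(OCOCF3)2 (2 equiv), DCE, 80 °C; then aq. NaHCO3/MeOH, rt
Reagents that add atoms: [bis(trifluoroacetoxy)iodo]benzene, O=C(OI(OC(=O)C(F)(F)F)c1ccccc1)C(F)(F)F
Why: Known Pd(II)/Pd(IV) ketone-directed ortho-C–H oxygenation: the acetyl C=O directs cyclopalladation to the single ortho C–H, PIFA oxidises the palladacycle, and C–O reductive elimination gives trifluoroacetate 4, which is hydrolysed on work-up. The electron-withdrawing pivalate damps non-directed oxidation of the ring.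

**Step 4**
Reactants: 5 4-acetyl-5-hydroxy-3-methoxy-2-methylphenyl pivalate
Product: 6 4-[(E)-3-(dimethylamino)acryloyl]-5-hydroxy-3-methoxy-2-methylphenyl pivalate
Conditions: DMF-DMA (3 equiv), toluene, 100 °C
Reagents that add atoms: N,N-dimethylformamide dimethyl acetal, COC(OC)N(C)C
Why: Standard enaminone condensation of an aryl methyl ketone with DMF-DMA; the push–pull alkene forms as the thermodynamic E isomer and the chelated phenol is not touched.

**Step 5**
Reactants: 6 4-[(E)-3-(dimethylamino)acryloyl]-5-hydroxy-3-methoxy-2-methylphenyl pivalate; 7 4-methoxybenzaldehyde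
Product: 10 5-methoxy-3-(4-methoxybenzyl)-6-methyl-4-oxo-4H-chromen-7-yl pivalate, via alkylidene iminium ion 8 (not isolated), via α-benzyl enaminone 9 (not isolated)
Conditions: L-proline (20 mol %), Hantzsch ester (1.3 equiv), EtOH, 45 °C; then AcOH, 80 °C
Reagents that add atoms: none
Why: Proposed new method: three-component reductive benzylation–annulation of an o-hydroxyaryl enaminone. Proline turns aldehyde 7 into an iminium ion, the nucleophilic α-carbon of 6 adds to it (Mannich), and the enaminone nitrogen pushes proline out to give the α,β-unsaturated iminium ion 8. Hantzsch ester delivers hydride to the benzylic β-carbon of 8 to give α-benzyl enaminone 9, and AcOH/heat then triggers phenol addition and loss of Me2NH to close the chromone. The buffered amine medium keeps 6 from cyclising early to the unreactive 3-H chromone, and hydride capture of 8 outcompetes attack by a second enaminone. The closest known reaction types are the organocatalytic three-component reductive alkylation of CH-acids with aldehydes and Hantzsch ester, the iminium-type conjugate transfer hydrogenation of enals, and the domino α-functionalisation/chromone annulation of o-hydroxyaryl enaminones with electrophiles.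

**Step 6**
Reactants: 10 5-methoxy-3-(4-methoxybenzyl)-6-methyl-4-oxo-4H-chromen-7-yl pivalate
Product: 11 7-hydroxy-5-methoxy-3-(4-methoxybenzyl)-6-methyl-4H-chromen-4-one
Conditions: K2CO3 (0.5 equiv), MeOH, 40 °C; then aq. NH4Cl
Reagents that add atoms: none
Why: Base-catalysed methanolysis (transesterification) of the aryl pivalate, helped by the good 7-chromonyl phenoxide leaving group; the chromone and both methyl ethers tolerate mild carbonate.

**Step 7**
Reactants: 11 7-hydroxy-5-methoxy-3-(4-methoxybenzyl)-6-methyl-4H-chromen-4-one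
Product: 13 7-hydroxy-5-methoxy-3-(4-methoxybenzyl)-6-methyl-4-oxo-4H-chromene-8-carbaldehyde (CNP0177360.0), via aldimine 12 (not isolated)
Conditions: HMTA (3 equiv), TFA, 75 °C; then 2 M aq. HCl, 60 °C
Reagents that add atoms: hexamethylenetetramine, C1N2CN3CN1CN(C2)C3; water, O
Why: Duff formylation: protonated HMTA aminomethylates C8, the only free position ortho to the 7-OH, internal hydride transfer gives aldimine 12, and aqueous acid hydrolyses it to the aldehyde. The anisyl ring is para-blocked and far less reactive than the phenol ring.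

**Compound list**
1 | 2',4'-dihydroxy-3'-methylacetophenone | CC(=O)c1ccc(O)c(C)c1O | starting material
2 | 4-acetyl-3-hydroxy-2-methylphenyl pivalate | CC(=O)c1ccc(OC(=O)C(C)(C)C)c(C)c1O | intermediate
3 | 4-acetyl-3-methoxy-2-methylphenyl pivalate | CC(=O)c1ccc(OC(=O)C(C)(C)C)c(C)c1OC | intermediate
4 | 4-acetyl-3-methoxy-2-methyl-5-(trifluoroacetoxy)phenyl pivalate | CC(=O)c1c(OC(=O)C(F)(F)F)cc(OC(=O)C(C)(C)C)c(C)c1OC | intermediate (not isolated)
5 | 4-acetyl-5-hydroxy-3-methoxy-2-methylphenyl pivalate | CC(=O)c1c(O)cc(OC(=O)C(C)(C)C)c(C)c1OC | intermediate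
6 | 4-[(E)-3-(dimethylamino)acryloyl]-5-hydroxy-3-methoxy-2-methylphenyl pivalate | CN(C)/C=C/C(=O)c1c(O)cc(OC(=O)C(C)(C)C)c(C)c1OC | intermediate
7 | 4-methoxybenzaldehyde | COc1ccc(C=O)cc1 | starting material
8 | N,N-dimethyl iminium ion of 2-(4-methoxybenzylidene)-3-oxo-3-aryl-propanal (aryl = 6-hydroxy-2-methoxy-3-methyl-4-pivaloyloxyphenyl; C=C geometry not controlled) | C[N+](C)=CC(=Cc1ccc(OC)cc1)C(=O)c1c(O)cc(OC(=O)C(C)(C)C)c(C)c1OC | intermediate (not isolated)
9 | 4-[3-(dimethylamino)-2-(4-methoxybenzyl)acryloyl]-5-hydroxy-3-methoxy-2-methylphenyl pivalate (E/Z not controlled) | CN(C)C=C(Cc1ccc(OC)cc1)C(=O)c1c(O)cc(OC(=O)C(C)(C)C)c(C)c1OC | intermediate (not isolated)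
10 | 5-methoxy-3-(4-methoxybenzyl)-6-methyl-4-oxo-4H-chromen-7-yl pivalate | COc1ccc(Cc2coc3cc(OC(=O)C(C)(C)C)c(C)c(OC)c3c2=O)cc1 | intermediate
11 | 7-hydroxy-5-methoxy-3-(4-methoxybenzyl)-6-methyl-4H-chromen-4-one | COc1ccc(Cc2coc3cc(O)c(C)c(OC)c3c2=O)cc1 | intermediate
12 | 7-hydroxy-8-(iminomethyl)-5-methoxy-3-(4-methoxybenzyl)-6-methyl-4H-chromen-4-one | COc1ccc(Cc2coc3c(C=N)c(O)c(C)c(OC)c3c2=O)cc1 | intermediate (not isolated)
13 | 7-hydroxy-5-methoxy-3-(4-methoxybenzyl)-6-methyl-4-oxo-4H-chromene-8-carbaldehyde | COc1ccc(Cc2coc3c(C=O)c(O)c(C)c(OC)c3c2=O)cc1 | target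

**Totals**
Total step count: 7. Longest linear sequence: 7 steps (from 1; aldehyde 7 enters at step 5).

**Three steps most likely to fail**

Step 3 (directed C–H hydroxylation). The ortho-methoxy group may twist the ketone out of plane and slow cyclopalladation, and PIFA may attack the electron-rich ring. The fallback sets out from 3 and comes back at 5. Iridium-catalysed carbonyl-directed ortho-C–H borylation of 3 ([Ir(OMe)(cod)]2, AsPh3, B2pin2, octane, 120 °C) gives 4-acetyl-3-methoxy-2-methyl-5-(4,4,5,5-tetramethyl-1,3,2-dioxaborolan-2-yl)phenyl pivalate F1. Oxidation of the C–B bond with Oxone in acetone–water at rt then gives phenol 5. This swaps an oxidative Pd(II)/Pd(IV) oxygenation for a redox-neutral borylation followed by a mild boronate oxidation.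

Step 5 (proposed new method). Risks are early cyclisation of 6 to the 3-unsubstituted chromone, 2:1 enaminone/aldehyde adducts, and slow iminium formation from the electron-rich aldehyde. The fallback uses known chemistry, sets out from 6 and comes back at 10. Iodine-triggered cyclisation of 6 (I2, CHCl3, rt) gives 3-iodo-5-methoxy-6-methyl-4-oxo-4H-chromen-7-yl pivalate F2. Negishi coupling of F2 with commercial 4-methoxybenzylzinc chloride (PdCl2(dppf), THF, 50 °C) then gives 10.

Step 7 (Duff formylation). The protonated chromone is a deactivated phenol, so yields may be low, and some formylation of the anisyl ring is possible. The fallback sets out from 11 and comes back at 13. Iodination with NIS (MeCN, 0 °C) at the only free phenol-ortho position gives 7-hydroxy-8-iodo-5-methoxy-3-(4-methoxybenzyl)-6-methyl-4H-chromen-4-one F3. Suzuki–Miyaura vinylation (potassium vinyltrifluoroborate, PdCl2(dppf), Et3N, n-PrOH, 80 °C) gives 7-hydroxy-5-methoxy-3-(4-methoxybenzyl)-6-methyl-8-vinyl-4H-chromen-4-one F4. Lemieux–Johnson cleavage of the styrene-type alkene (OsO4 cat., NaIO4, 2,6-lutidine, dioxane–water, rt) gives 13; the electron-poor chromone C2=C3 bond should react more slowly than the vinyl group.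

**Further compounds**
F1 | step 3 | 4-acetyl-3-methoxy-2-methyl-5-(4,4,5,5-tetramethyl-1,3,2-dioxaborolan-2-yl)phenyl pivalate | CC(=O)c1c(B2OC(C)(C)C(C)(C)O2)cc(OC(=O)C(C)(C)C)c(C)c1OC
F2 | step 5 | 3-iodo-5-methoxy-6-methyl-4-oxo-4H-chromen-7-yl pivalate | COc1c(C)c(OC(=O)C(C)(C)C)cc2occ(I)c(=O)c12
F3 | step 7 | 7-hydroxy-8-iodo-5-methoxy-3-(4-methoxybenzyl)-6-methyl-4H-chromen-4-one | COc1ccc(Cc2coc3c(I)c(O)c(C)c(OC)c3c2=O)cc1
F4 | step 7 | 7-hydroxy-5-methoxy-3-(4-methoxybenzyl)-6-methyl-8-vinyl-4H-chromen-4-one | COc1ccc(Cc2coc3c(C=C)c(O)c(C)c(OC)c3c2=O)cc1
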